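## Retrosynthetic overview
- The C1 acylal and C3=C4 dienol-ether pyran come last, by cyclising an iridoid dialdehyde to its lactol and acylating it with isovaleryl chloride. C9–H and the C1 anomeric centre are set there.
- The C9 substituent (C1) comes from a C9 ketone by Wittig methoxymethylenation. The C4–C3–C11 unit comes from Stille coupling of a 2-stannylallyl isovalerate onto a C5 vinyl iodide, then hydroboration/oxidation to the C3 aldehyde.
- The cyclopentene is built first from commercial (R)-4-silyloxycyclopentenone. C7 is taken from the chiral pool. C8/C10 are set by α′-methylenation, then epoxidation anti to OTBS, then opening of the epoxide with salicylate.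

**Conventions.** Iridoid numbering is used (C1, C3–C11). "β" means the face carrying H‑9. In the target: C7‑OAc β, C10 β, C8‑OH α, C9‑H β, C1 α.

**Assumption.** C9 and C1 are set under thermodynamic/anomeric control, with the natural isomer major and any epimers separable by HPLC. 2‑Bromoallyl alcohol is taken as commercial.

## Route

**Step 1**
Reactants: 1 (2‑bromoallyl alcohol), 2 (isovaleryl chloride)
Product: 3 (2‑bromoallyl 3‑methylbutanoate)
Conditions: pyridine, DMAP (cat.), CH2Cl2, 0 °C
Reagents that add atoms: isovaleryl chloride, CC(C)CC(=O)Cl (compound 2)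
Why: Standard O‑acylation of the primary alcohol; no stereocentres.

**Step 2**
Reactants: 3
Product: 4 (2‑(tributylstannyl)allyl 3‑methylbutanoate)
Conditions: (Bu3Sn)2, Pd(PPh3)4, toluene, 100 °C
Reagents that add atoms: hexabutylditin, CCCC[Sn](CCCC)(CCCC)[Sn](CCCC)(CCCC)CCCC
Why: Pd‑catalysed distannane coupling (Stille‑type stannylation) of the vinyl bromide gives the C3–C4–C11 vinylstannane with the C11 ester already in place.

**Step 3**
Reactants: 5 ((R)‑4‑TBSO‑cyclopent‑2‑enone)
Product: 6 ((4S,5R)‑4‑TBSO‑5‑(hydroxymethyl)cyclopent‑2‑enone, trans)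
Conditions: LDA, THF, −78 °C; then monomeric HCHO, −78 °C
Reagents that add atoms: formaldehyde, C=O
Why: Kinetic α′‑enolate aldol. The electrophile enters anti to the β‑OTBS; this new C8 centre is destroyed in the next step.

**Step 4**
Reactants: 6
Product: 7 ((S)‑4‑TBSO‑5‑methylenecyclopent‑2‑enone)
Conditions: MsCl, Et3N, CH2Cl2, 0 °C; then DBU, rt
Reagents that add atoms: none
Why: Mesylation then E1cB elimination gives the exocyclic α‑methylene enone (the C8=C10 alkene).

**Step 5**
Reactants: 7
Product: 8 (C8 spiro‑epoxide, epoxide O α, CH2 β; (R) at C8)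
Conditions: 30% H2O2, 1 M NaOH, MeOH, 0 °C
Reagents that add atoms: hydrogen peroxide, OO
Why: Weitz–Scheffer nucleophilic epoxidation of the more electrophilic, unhindered exocyclic enone alkene. Ring closure occurs anti to the β‑OTBS, which sets C8 (O α, C10 β).

**Step 6**
Reactants: 8
Product: 9 (free C7 alcohol)
Conditions: HF·pyridine, pyridine/THF, 0 °C to rt
Reagents that add atoms: none
Why: Buffered silyl ether cleavage; the epoxide and enone survive.

**Step 7**
Reactants: 9
Product: 10 (C7 acetate, β)
Conditions: Ac2O, pyridine, DMAP, CH2Cl2, 0 °C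
Reagents that add atoms: acetic anhydride, CC(=O)OC(C)=O
Why: O‑acetylation with retention; the epoxide has no enolisable α′‑H left, so C7 is not at risk.

**Step 8**
Reactants: 10, 11 (salicylic acid)
Product: 12 ((4S,5R)‑4‑acetoxy‑5‑hydroxy‑5‑[(2‑hydroxybenzoyl)oxymethyl]cyclopent‑2‑enone)
Conditions: Et3N (or Cs2CO3), DMF, 60–70 °C
Reagents that add atoms: salicylic acid, OC(=O)c1ccccc1O (compound 11)
Why: SN2 opening of the spiro‑epoxide by carboxylate at the CH2 terminus. The C8–O bond is not touched, so C8 configuration is retained and the C8‑OH/C10‑salicylate pair of the target is formed.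

**Step 9**
Reactants: 12
Product: 13 (5‑iodo enone, i.e. C5–I)
Conditions: I2, pyridine, CH2Cl2/CCl4, 0 °C to rt
Reagents that add atoms: iodine, II
Why: Johnson α‑iodination (iodine addition–elimination) of the enone gives the C5 vinyl iodide.

**Step 10**
Reactants: 13
Product: 14 (C9=CH–OMe enol ether, E/Z mixture)
Conditions: [Ph3PCH2OMe]Cl, KOt‑Bu (≥4 equiv), THF, 0 °C to rt
Reagents that add atoms: methoxymethylenetriphenylphosphorane, COC=P(c1ccccc1)(c1ccccc1)c1ccccc1
Why: Wittig one‑carbon homologation installs C1 on the C9 ketone; extra base covers the OH and phenol.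

**Step 11**
Reactants: 14
Product: 15 (C1 dimethyl acetal, C9 epimeric mixture, C5=C6 retained)
Conditions: MeOH, HC(OMe)3, CSA (cat.), 0 °C
Reagents that add atoms: methanol, CO
Why: Acid‑catalysed enol ether to acetal by kinetic α‑protonation at C9 (Ringold‑type deconjugation), which keeps C5=C6 out of conjugation with C1. The C9 configuration is reset in Step 15.

**Step 12**
Reactants: 15, 4
Product: 16 (C5–C(=CH2)CH2OiVal coupled diene acetal)
Conditions: Pd2(dba)3, AsPh3, CuI, DMF, rt to 45 °C
Reagents that add atoms: none (the stannane 4 is the coupling partner)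
Why: Stille coupling of the vinyl iodide installs C4/C3/C11 with C3 as a terminal alkene.

**Step 13**
Reactants: 16
Product: 17 (C3 primary alcohol; new C4 centre, epimeric)
Conditions: 9‑BBN, THF, 0 °C to rt; then NaBO3·4H2O, THF/H2O
Reagents that add atoms: sodium perborate as a HOO⁻ source, OO
Why: Anti‑Markovnikov hydroboration/oxidation at the unhindered terminal alkene, leaving the esters, acetal and C5=C6 intact. The C4 centre is planarised in Step 14.

**Step 14**
Reactants: 17
Product: 18 (C3 aldehyde)
Conditions: Dess–Martin periodinane, NaHCO3, CH2Cl2, 0 °C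
Reagents that add atoms: none
Why: Buffered mild oxidation to the aldehyde, compatible with the acetal.

**Step 15**
Reactants: 18
Product: 19 (lactol, in equilibrium with the 1,5‑dialdehyde)
Conditions: Amberlyst‑15, acetone/H2O, 40 °C
Reagents that add atoms: water, O
Why: Acetal hydrolysis unmasks C1‑CHO. The C3 aldehyde enolises as the dienol and closes onto C1 to give the lactol, with C9 equilibrating to the more stable epimer (C1 cis to C8‑OH).

**Step 16**
Reactants: 19, 2 (isovaleryl chloride)
Product: 20 (target)
Conditions: pyridine, DMAP (cat.), CH2Cl2, −20 to 0 °C, 1.1 equiv acid chloride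
Reagents that add atoms: isovaleryl chloride, CC(C)CC(=O)Cl (compound 2)
Why: Acylation of the most nucleophilic lactol OH traps the acylal; the anomeric effect sets C1, and chromatography removes any epimer.

## Compound list
1 | 2‑bromoallyl alcohol | C=C(Br)CO | starting material
2 | isovaleryl chloride | CC(C)CC(=O)Cl | starting material
3 | 2‑bromoallyl 3‑methylbutanoate | C=C(Br)COC(=O)CC(C)C | intermediate
4 | 2‑(tributylstannyl)allyl 3‑methylbutanoate | C=C([Sn](CCCC)(CCCC)CCCC)COC(=O)CC(C)C | intermediate
5 | (R)‑4‑TBSO‑cyclopent‑2‑enone | O=C1C=C[C@H](O[Si](C)(C)C(C)(C)C)C1 | starting material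
6 | trans‑5‑(hydroxymethyl) aldol product | O=C1C=C[C@H](O[Si](C)(C)C(C)(C)C)[C@H]1CO | intermediate
7 | 5‑methylene enone | O=C1C=C[C@H](O[Si](C)(C)C(C)(C)C)C1=C | intermediate
8 | spiro‑epoxide (O α, CH2 β), TBS ether | O=C1C=C[C@H](O[Si](C)(C)C(C)(C)C)[C@]12CO2 | intermediate
9 | spiro‑epoxide, free C7‑OH | O=C1C=C[C@H](O)[C@]12CO2 | intermediate
10 | spiro‑epoxide, C7‑OAc | O=C1C=C[C@H](OC(C)=O)[C@]12CO2 | intermediate
11 | salicylic acid | OC(=O)c1ccccc1O | starting material
12 | 4‑acetoxy‑5‑hydroxy‑5‑(salicyloyloxymethyl)cyclopentenone | O=C1C=C[C@H](OC(C)=O)[C@]1(O)COC(=O)c1ccccc1O | intermediate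
13 | 2‑iodo enone | O=C1C(I)=C[C@H](OC(C)=O)[C@]1(O)COC(=O)c1ccccc1O | intermediate
14 | C9=CHOMe enol ether (E/Z) | COC=C1C(I)=C[C@H](OC(C)=O)[C@]1(O)COC(=O)c1ccccc1O | intermediate
15 | dimethyl acetal, vinyl iodide (C9 undefined) | COC(OC)C1C(I)=C[C@H](OC(C)=O)[C@]1(O)COC(=O)c1ccccc1O | intermediate
16 | Stille product (C9 undefined) | COC(OC)C1C(C(=C)COC(=O)CC(C)C)=C[C@H](OC(C)=O)[C@]1(O)COC(=O)c1ccccc1O | intermediate
17 | C3 alcohol (C9, C4 undefined) | COC(OC)C1C(C(CO)COC(=O)CC(C)C)=C[C@H](OC(C)=O)[C@]1(O)COC(=O)c1ccccc1O | intermediate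
18 | C3 aldehyde (C9, C4 undefined) | COC(OC)C1C(C(C=O)COC(=O)CC(C)C)=C[C@H](OC(C)=O)[C@]1(O)COC(=O)c1ccccc1O | intermediate
19 | lactol (C1 anomeric mixture) | CC(=O)O[C@H]1C=C2C(COC(=O)CC(C)C)=COC(O)[C@@H]2[C@@]1(O)COC(=O)c1ccccc1O | intermediate
20 | target | CC(=O)O[C@H]1C=C2C(COC(=O)CC(C)C)=CO[C@@H](OC(=O)CC(C)C)[C@@H]2[C@@]1(O)COC(=O)c1ccccc1O | target

## Totals
- Total steps: 16.
- Longest linear sequence: 14 (compound 5 to compound 20, Steps 3–16).

## Three steps most likely to fail
1. **Step 3 (α′‑aldol of the 4‑silyloxyenone, then the Step 5 epoxide facial selectivity).** The α′‑enolate can undergo β‑elimination of OTBS, and the Step 5 facial selectivity is only argued from sterics.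
   - Fallback: set C7/C8 differently. Start from cyclopentane‑1,3‑dione, build 2‑hydroxy‑2‑(hydroxymethyl)‑1,3‑dione, set C7 and C8 together by CBS or ketoreductase desymmetrising reduction, then dehydrogenate to the enone and rejoin the route at Step 8.
2. **Steps 10–11 (methoxymethylene Wittig on the hindered ketone, then kinetic α‑protonation).** The ketone is flanked by a quaternary carbon, and protonation may go to C6 instead of C9, which would shift the alkene into conjugation.
   - Fallback: Luche reduction of the C9 ketone, then Pd(0)‑catalysed allylic substitution of the C9 allylic carbonate with nitromethane and Nef oxidation to the C1 aldehyde.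
3. **Steps 15–16 (dialdehyde ⇌ lactol, then acylation).** The dienolate can be O‑acylated acyclically, the phenol can be acylated, and C9/C1 may come out as mixtures.
   - Fallback: form the pyran as a fused enol lactone by Ag‑ or Au‑mediated cyclisation of a C1 acid onto an activated C3 unit, then DIBAL to the lactol and acylate, or use an intramolecular hetero‑Diels–Alder with an enol‑ester dienophile so the C1 acylal forms in the ring‑forming step.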